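**Strategy.** Ring C is cut at O1–C8a, C4–C4a and O1–C2, which leaves 3,4,5,6-tetramethoxybenzyne and a ring-B arylpropiolic acid. The feature exploited lies in ring A. C5, C6, C7 and C8 all carry oxygen, so with O5 kept as a methyl ether the aryne whose triple bond joins C4a and C8a is mirror-symmetric. Both orientations of addition therefore give the same chromone. A single fluoride-triggered operation couples the fragments, moves the acyl group from O to C and closes the pyranone. Its precursors are the hexasubstituted 2-silylaryl triflate 8 and the dibenzyl-protected acid 15. O3 is added afterwards, and chelation to C4=O finally singles out the C5 methyl ether.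

Key step: step 8

Remark on the chemistry: the target has no stereocentre, and the C2–C1′ axis carries too little ortho bulk to be configurationally stable. The compound is therefore achiral and no enantiomer has to be selected. The only stereocentres of the route (epoxide 19, racemic) vanish in the flask in which they form.

**Ring A fragment**

Step 1
Reactants: 1 1,2,3,4-tetramethoxybenzene
Product: 4 2,3,4,5-tetramethoxyphenol, via aryllithium 2 (not isolated), via lithium aryltrimethoxyborate 3 (not isolated)
Conditions: n-BuLi, TMEDA, THF, 0 °C; B(OMe)3, −78 °C → rt; AcOH, 30% H2O2, 0 °C → rt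
Reagents that add atoms: n-butyllithium [Li]CCCC (Li of 2 and 3 only); trimethyl borate COB(OC)OC (3 only); hydrogen peroxide OO (phenol oxygen of 4)
Why: Methoxy-directed ortho-lithiation (the two free ring positions are equivalent), borylation and the peroxide-induced 1,2-aryl shift from boron to oxygen form a standard one-flask arene-to-phenol sequence, and the cold, weakly acidic oxidation spares the electron-rich phenol.

Step 2
Reactants: 4 2,3,4,5-tetramethoxyphenol
Product: 5 2-bromo-3,4,5,6-tetramethoxyphenol
Conditions: NBS (1.0 equiv), dry CH2Cl2, −78 → 0 °C, dark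
Reagents that add atoms: N-bromosuccinimide O=C1CCC(=O)N1Br
Why: Electrophilic aromatic bromination can only strike the single remaining C–H, which lies ortho to the free hydroxyl, and one equivalent of NBS in a dry, cold medium avoids oxidative demethylation of the 4-methoxyphenol unit to a quinone.

Step 3
Reactants: 5 2-bromo-3,4,5,6-tetramethoxyphenol
Product: 8 2,3,4,5-tetramethoxy-6-(trimethylsilyl)phenyl trifluoromethanesulfonate, via aryl silyl ether 6 (not isolated), via lithium 2-silylphenoxide 7 (not isolated)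
Conditions: HMDS, THF, reflux, then evaporation; n-BuLi, THF, −78 °C; Tf2O, −78 °C → rt
Reagents that add atoms: hexamethyldisilazane C[Si](C)(C)N[Si](C)(C)C; n-butyllithium [Li]CCCC (Li of 7 only); triflic anhydride O=S(=O)(OS(=O)(=O)C(F)(F)F)C(F)(F)F
Why: O-Silylation, bromine–lithium exchange and a retro-Brook 1,3-shift of silicon from oxygen to the carbanion give phenoxide 7, and its triflation completes the standard sequence to 2-silylaryl triflate aryne precursors.

**Ring B fragment**

Step 4
Reactants: 9 3,4-bis(benzyloxy)benzaldehyde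
Product: 11 3,4-bis(benzyloxy)phenol, via aryl formate 10 (not isolated)
Conditions: mCPBA, CH2Cl2, 0 °C → rt, aq. NaHCO3 wash; then K2CO3 (cat.), MeOH, rt
Reagents that add atoms: 3-chloroperbenzoic acid O=C(OO)c1cccc(Cl)c1
Why: In this Baeyer–Villiger (Dakin-type) oxidation the electron-rich aryl group migrates in preference to hydride to give formate 10, and base-catalysed transesterification frees the phenol without touching the benzyl ethers.

Step 5
Reactants: 11 3,4-bis(benzyloxy)phenol
Product: 12 1,2-bis(benzyloxy)-4-methoxybenzene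
Conditions: MeI, K2CO3, acetone, reflux
Reagents that add atoms: iodomethane CI
Why: Williamson etherification of the only acidic OH.

Step 6
Reactants: 12 1,2-bis(benzyloxy)-4-methoxybenzene
Product: 13 1,2-bis(benzyloxy)-4-iodo-5-methoxybenzene
Conditions: NIS (1.0 equiv), TFA (cat.), MeCN, 0 °C → rt
Reagents that add atoms: N-iodosuccinimide O=C1CCC(=O)N1I
Why: Electrophilic aromatic iodination should go to C5 of 12 (ortho to OMe, para to the C2 benzyloxy group), because C3 is wedged between two alkoxy groups and C6 is activated by one ortho oxygen only.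

Step 7
Reactants: 13 1,2-bis(benzyloxy)-4-iodo-5-methoxybenzene; 14 propiolic acid
Product: 15 3-[4,5-bis(benzyloxy)-2-methoxyphenyl]prop-2-ynoic acid
Conditions: Pd(PPh3)4 (cat.), DBU (2.5 equiv), DMSO, 35 °C; aq. HCl work-up
Reagents that add atoms: none
Why: This is a copper-free Sonogashira coupling of an aryl iodide with propiolic acid as its amidinium salt, and near room temperature without copper the alkynoate should keep its CO2 unit, so 15 is collected by acid–base extraction.

**Union and completion**

Step 8
Reactants: 8 2,3,4,5-tetramethoxy-6-(trimethylsilyl)phenyl trifluoromethanesulfonate (1.5 equiv); 15 3-[4,5-bis(benzyloxy)-2-methoxyphenyl]prop-2-ynoic acid (1.0 equiv)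
Product: 18 2-[4,5-bis(benzyloxy)-2-methoxyphenyl]-5,6,7,8-tetramethoxy-4H-chromen-4-one, via tetramethoxybenzyne 16 (not isolated), via 2-hydroxyaryl ynone 17 (not isolated)
Conditions: CsF (4 equiv), dry THF, 125 °C, sealed tube
Reagents that add atoms: none
Why: Fluoride strips silicon from 8 and triflate departs to give aryne 16; the caesium carboxylate of 15 adds through oxygen, the 2-(acyloxy)aryl anion attacks its own ester carbonyl (4-exo-trig), and the strained benzoxetene alkoxide collapses to the phenoxide of 17, an anionic ortho-Fries-type acyl shift. The closest known reaction type is the fluoride-mediated insertion of arynes into the C–O bond of carboxylic acids in hot THF, which with 3-arylpropiolic acids runs on to flavones. Ring C, the only ring retained, closes by 6-endo-dig oxa-Michael addition of the phenoxide oxygen to the ynone β-carbon (C2), and the resulting C3 carbanion takes back the proton that the acid had parked on fluoride. No stereocentre is formed. Aryne regiochemistry is not an issue because 16 has a mirror plane through the midpoints of C4a≡C8a and C6–C7, while 6-endo should beat 5-exo because donor-rich ring B places the electrophilic end of the ynone on C2 and aprotic base-mediated closures of such ynones generally follow the Michael mode. The acyl shift must outrun protonation of the aryl anion, which is why a poorly ionising ether solvent, high temperature, sparingly soluble CsF (slow aryne release) and an excess of the short-sequence partner 8 are chosen.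

Step 9
Reactants: 18 2-[4,5-bis(benzyloxy)-2-methoxyphenyl]-5,6,7,8-tetramethoxy-4H-chromen-4-one
Product: 20 2-[4,5-bis(benzyloxy)-2-methoxyphenyl]-3-hydroxy-5,6,7,8-tetramethoxy-4H-chromen-4-one, via flavone 2,3-epoxide 19 (not isolated)
Conditions: DMDO (stock solution in acetone), CH2Cl2, 0 °C → rt; then p-TsOH (cat.)
Reagents that add atoms: dimethyldioxirane CC1(C)OO1
Why: Neutral oxygen transfer from DMDO to the enol-ether-like C2=C3 bond gives the racemic, necessarily cis-fused epoxide 19, which acid opens at C2 to a cation stabilised by O1 and ring B and which then loses H3 to give the flavonol, so both transient stereocentres disappear.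

Step 10
Reactants: 20 2-[4,5-bis(benzyloxy)-2-methoxyphenyl]-3-hydroxy-5,6,7,8-tetramethoxy-4H-chromen-4-one
Product: 21 2-[4,5-bis(benzyloxy)-2-methoxyphenyl]-3,5,6,7,8-pentamethoxy-4H-chromen-4-one
Conditions: MeI, K2CO3, acetone, reflux
Reagents that add atoms: iodomethane CI
Why: Williamson etherification of the single free hydroxyl (O3).

Step 11
Reactants: 21 2-[4,5-bis(benzyloxy)-2-methoxyphenyl]-3,5,6,7,8-pentamethoxy-4H-chromen-4-one
Product: 22 2-(4,5-dihydroxy-2-methoxyphenyl)-5-hydroxy-3,6,7,8-tetramethoxy-4H-chromen-4-one (5,4′,5′-trihydroxy-3,6,7,8,2′-pentamethoxyflavone)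
Conditions: BCl3 (excess), pentamethylbenzene (excess), CH2Cl2, −78 → 0 °C, argon; then degassed H2O
Reagents that add atoms: none
Why: In this Lewis-acid ether cleavage BCl3 ionises the two aryl benzyl ethers at −78 °C while pentamethylbenzene captures the benzyl cation (Friedel–Crafts) before it can alkylate ring B, and on warming the six-membered C4=O···B···O5 chelate directs chloride to the C5 methyl group only, leaving intact the unchelated methyl ethers and the O3 methyl, which can form only a five-ring chelate.

**Compound list**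

1 | 1,2,3,4-tetramethoxybenzene | COc1ccc(OC)c(OC)c1OC | starting material
2 | (2,3,4,5-tetramethoxyphenyl)lithium | [Li]c1cc(OC)c(OC)c(OC)c1OC | intermediate
3 | lithium trimethoxy(2,3,4,5-tetramethoxyphenyl)borate | [Li+].CO[B-](OC)(OC)c1cc(OC)c(OC)c(OC)c1OC | intermediate
4 | 2,3,4,5-tetramethoxyphenol | COc1cc(O)c(OC)c(OC)c1OC | intermediate
5 | 2-bromo-3,4,5,6-tetramethoxyphenol | COc1c(O)c(Br)c(OC)c(OC)c1OC | intermediate
6 | (2-bromo-3,4,5,6-tetramethoxyphenoxy)trimethylsilane | COc1c(O[Si](C)(C)C)c(Br)c(OC)c(OC)c1OC | intermediate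
7 | lithium 2,3,4,5-tetramethoxy-6-(trimethylsilyl)phenoxide | [Li+].COc1c([O-])c([Si](C)(C)C)c(OC)c(OC)c1OC | intermediate
8 | 2,3,4,5-tetramethoxy-6-(trimethylsilyl)phenyl trifluoromethanesulfonate | COc1c(OC)c(OC)c(OC)c(OS(=O)(=O)C(F)(F)F)c1[Si](C)(C)C | intermediate
9 | 3,4-bis(benzyloxy)benzaldehyde | O=Cc1ccc(OCc2ccccc2)c(OCc2ccccc2)c1 | starting material
10 | 3,4-bis(benzyloxy)phenyl formate | O=COc1ccc(OCc2ccccc2)c(OCc2ccccc2)c1 | intermediate
11 | 3,4-bis(benzyloxy)phenol | Oc1ccc(OCc2ccccc2)c(OCc2ccccc2)c1 | intermediate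
12 | 1,2-bis(benzyloxy)-4-methoxybenzene | COc1ccc(OCc2ccccc2)c(OCc2ccccc2)c1 | intermediate
13 | 1,2-bis(benzyloxy)-4-iodo-5-methoxybenzene | COc1cc(OCc2ccccc2)c(OCc2ccccc2)cc1I | intermediate
14 | propiolic acid | C#CC(=O)O | starting material
15 | 3-[4,5-bis(benzyloxy)-2-methoxyphenyl]prop-2-ynoic acid | COc1cc(OCc2ccccc2)c(OCc2ccccc2)cc1C#CC(=O)O | intermediate
16 | 3,4,5,6-tetramethoxybenzyne | COC1=C(OC)C(OC)=C(OC)C#C1 | intermediate
17 | 3-[4,5-bis(benzyloxy)-2-methoxyphenyl]-1-(2-hydroxy-3,4,5,6-tetramethoxyphenyl)prop-2-yn-1-one (present in the flask as its caesium phenoxide) | COc1cc(OCc2ccccc2)c(OCc2ccccc2)cc1C#CC(=O)c1c(O)c(OC)c(OC)c(OC)c1OC | intermediate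
18 | 2-[4,5-bis(benzyloxy)-2-methoxyphenyl]-5,6,7,8-tetramethoxy-4H-chromen-4-one | COc1cc(OCc2ccccc2)c(OCc2ccccc2)cc1-c1cc(=O)c2c(OC)c(OC)c(OC)c(OC)c2o1 | intermediate
19 | 1a-[4,5-bis(benzyloxy)-2-methoxyphenyl]-3,4,5,6-tetramethoxy-1a,7a-dihydro-7H-oxireno[2,3-b]chromen-7-one (racemic, cis-fused; one enantiomer drawn) | O=C1c2c(OC)c(OC)c(OC)c(OC)c2O[C@@]2(c3cc(OCc4ccccc4)c(OCc4ccccc4)cc3OC)O[C@@H]12 | intermediate
20 | 2-[4,5-bis(benzyloxy)-2-methoxyphenyl]-3-hydroxy-5,6,7,8-tetramethoxy-4H-chromen-4-one | COc1cc(OCc2ccccc2)c(OCc2ccccc2)cc1-c1oc2c(OC)c(OC)c(OC)c(OC)c2c(=O)c1O | intermediate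
21 | 2-[4,5-bis(benzyloxy)-2-methoxyphenyl]-3,5,6,7,8-pentamethoxy-4H-chromen-4-one | COc1cc(OCc2ccccc2)c(OCc2ccccc2)cc1-c1oc2c(OC)c(OC)c(OC)c(OC)c2c(=O)c1OC | intermediate
22 | 5,4′,5′-trihydroxy-3,6,7,8,2′-pentamethoxyflavone (achiral) | COc1cc(O)c(O)cc1-c1oc2c(OC)c(OC)c(OC)c(O)c2c(=O)c1OC | target

**Total step count:** 11. **Longest linear sequence:** 8 steps (steps 4–11, from 9). The ring A branch (steps 1–3) joins at step 8.

**Steps most likely to fail**

1. Step 8. The aryl anion may pick up a proton before the acyl group migrates, which would end in plain O-arylation. The propiolate may lose CO2 at 125 °C, or the phenoxide may close in the 5-exo mode. The fallback sets out from 5 and 15 and comes back at 17, and from there at 18. It gives up the aryne and makes the C4–C4a bond by acylating an aryllithium. Bromophenol 5 is protected (MOMCl, i-Pr2NEt, CH2Cl2) as 1-bromo-2,3,4,5-tetramethoxy-6-(methoxymethoxy)benzene F1. Acid 15 is condensed with MeNHOMe·HCl (EDC, i-Pr2NEt) to 3-[4,5-bis(benzyloxy)-2-methoxyphenyl]-N-methoxy-N-methylprop-2-ynamide F2. Bromine–lithium exchange on F1 (n-BuLi, THF, −78 °C) gives [2,3,4,5-tetramethoxy-6-(methoxymethoxy)phenyl]lithium F3. F3 is acylated by F2 (cold aq. NH4Cl quench) to 3-[4,5-bis(benzyloxy)-2-methoxyphenyl]-1-[2,3,4,5-tetramethoxy-6-(methoxymethoxy)phenyl]prop-2-yn-1-one F4. HCl in MeOH then frees 17, and DMAP in DMF closes it 6-endo to 18.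

2. Step 9. Oxygen transfer to the twisted, hindered C2=C3 bond may be slow. Oxidation of the electron-rich rings or of the benzylic C–H bonds could then compete. The fallback sets out from 18 and comes back at 20, and it replaces electrophilic oxidation by deprotonation at C3. LDA (THF, −78 °C) gives {2-[4,5-bis(benzyloxy)-2-methoxyphenyl]-5,6,7,8-tetramethoxy-4-oxo-4H-chromen-3-yl}lithium F5. B(OMe)3 converts it into lithium {2-[4,5-bis(benzyloxy)-2-methoxyphenyl]-5,6,7,8-tetramethoxy-4-oxo-4H-chromen-3-yl}trimethoxyborate F6. AcOH/H2O2 then oxidises the C–B bond to the flavonol 20.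

3. Step 11. Further methyl groups (at O6 or O3) may be lost once the boron chelate has formed. Benzyl transfer to ring B may escape the scavenger, and the freed catechol may oxidise in air during work-up. The fallback sets out from 21 and comes back at 22. It splits the deprotection into two orthogonal operations and releases the catechol last, under hydrogen. MgI2·OEt2 (THF–toluene, 60 °C) cleaves only the carbonyl-chelated C5 methyl ether to give 2-[4,5-bis(benzyloxy)-2-methoxyphenyl]-5-hydroxy-3,6,7,8-tetramethoxy-4H-chromen-4-one F7. Hydrogenolysis (H2, Pd/C, EtOAc–MeOH) then removes both benzyl groups to give 22.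

**Further compounds**

F1 | step 8 | 1-bromo-2,3,4,5-tetramethoxy-6-(methoxymethoxy)benzene | COCOc1c(Br)c(OC)c(OC)c(OC)c1OC
F2 | step 8 | 3-[4,5-bis(benzyloxy)-2-methoxyphenyl]-N-methoxy-N-methylprop-2-ynamide | COc1cc(OCc2ccccc2)c(OCc2ccccc2)cc1C#CC(=O)N(C)OC
F3 | step 8 | [2,3,4,5-tetramethoxy-6-(methoxymethoxy)phenyl]lithium | [Li]c1c(OCOC)c(OC)c(OC)c(OC)c1OC
F4 | step 8 | 3-[4,5-bis(benzyloxy)-2-methoxyphenyl]-1-[2,3,4,5-tetramethoxy-6-(methoxymethoxy)phenyl]prop-2-yn-1-one | COCOc1c(OC)c(OC)c(OC)c(OC)c1C(=O)C#Cc1cc(OCc2ccccc2)c(OCc2ccccc2)cc1OC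
F5 | step 9 | {2-[4,5-bis(benzyloxy)-2-methoxyphenyl]-5,6,7,8-tetramethoxy-4-oxo-4H-chromen-3-yl}lithium | COc1cc(OCc2ccccc2)c(OCc2ccccc2)cc1-c1oc2c(OC)c(OC)c(OC)c(OC)c2c(=O)c1[Li]
F6 | step 9 | lithium {2-[4,5-bis(benzyloxy)-2-methoxyphenyl]-5,6,7,8-tetramethoxy-4-oxo-4H-chromen-3-yl}trimethoxyborate | COc1cc(OCc2ccccc2)c(OCc2ccccc2)cc1-c1oc2c(OC)c(OC)c(OC)c(OC)c2c(=O)c1[B-](OC)(OC)OC.[Li+]
F7 | step 11 | 2-[4,5-bis(benzyloxy)-2-methoxyphenyl]-5-hydroxy-3,6,7,8-tetramethoxy-4H-chromen-4-one | COc1cc(OCc2ccccc2)c(OCc2ccccc2)cc1-c1oc2c(OC)c(OC)c(OC)c(O)c2c(=O)c1OC
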